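**Strategy.** The ten-membered ring is disconnected at C1–C2 (germacrane numbering: C1 ketone, C4–C5 epoxide, butenolide ring B fused at C6–C7). The key step exploits the plain C2–C3 methylene pair beside the C1 carbonyl: a primary C2 iodide becomes a non-basic alkylchromium that adds to the C1 aldehyde and closes the carbocycle in one operation, while ring B, its acidic C6–H and the esters survive. The precursor is a seco iodo-aldehyde in which ring B and the E-configured C4=C5 alkene act as turn elements. Ring B comes from a halo-aldol and a nickel/chromium coupling–lactonisation; C1 oxidation and outer-face epoxidation of C4=C5 finish the synthesis.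

Key step: step 13

Remark: germacrane numbering of the target is used for every intermediate (C1 ketone, C2/C3 methylenes, C4/C5 epoxide carbons, C6 lactone carbinol, C7=C11 butenolide alkene, C12 lactone carbonyl, C13 acetoxymethyl, C8 angelate carbinol, C9 methylene, C10 methyl-bearing carbon). Compounds 1, 6, 10 and 13 are taken as commercial.

Step 1
Reactants: 1 but-3-yn-1-ol
Product: 3 (E)-3-methylpent-2-ene-1,5-diol, via alkenylalane 2 (not isolated)
Conditions: Me3Al, Cp2ZrCl2 (cat.), CH2Cl2, 0 °C to rt; then n-BuLi, (CH2O)n, THF, −78 °C to rt; aq. HCl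
Reagents that add atoms: trimethylaluminium C[Al](C)C; formaldehyde (as paraformaldehyde) C=O
Why: Negishi zirconium-catalysed carboalumination should add methyl and aluminium syn across the terminal alkyne (methyl to the internal carbon), and hydroxymethylation of the alanate with retention fixes the E geometry of the future C4=C5 alkene.

Step 2
Reactants: 3 (E)-3-methylpent-2-ene-1,5-diol
Product: 4 (E)-5-hydroxy-3-methylpent-2-enal
Conditions: MnO2, CH2Cl2, rt
Reagents that add atoms: none
Why: Activated MnO2 should oxidise only the allylic primary alcohol (future C6) and leave the saturated primary alcohol and the alkene geometry untouched.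

Step 3
Reactants: 4 (E)-5-hydroxy-3-methylpent-2-enal
Product: 5 (E)-5-iodo-3-methylpent-2-enal
Conditions: I2, PPh3, imidazole, CH2Cl2, 0 °C
Reagents that add atoms: iodine II
Why: Appel iodination should convert the remaining primary alcohol (C2) into the iodide under near-neutral conditions that the E-enal tolerates.

Step 4
Reactants: 6 (S)-3-bromo-2-methylpropan-1-ol
Product: 7 (S)-(3-bromo-2-methylpropoxy)(tert-butyl)dimethylsilane
Conditions: TBSCl, imidazole, DMF, rt
Reagents that add atoms: tert-butyldimethylsilyl chloride C[Si](C)(Cl)C(C)(C)C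
Why: Standard silylation protects the future C1 oxygen of the chiral-pool block, whose stereocentre becomes C10 of the target unchanged.

Step 5
Reactants: 7 (S)-(3-bromo-2-methylpropoxy)(tert-butyl)dimethylsilane
Product: 9 (R)-4-(tert-butyldimethylsilyloxy)-3-methylbutanal, via Grignard reagent 8 (not isolated)
Conditions: Mg, THF, rt; then DMF, 0 °C; aq. NH4Cl
Reagents that add atoms: N,N-dimethylformamide CN(C)C=O
Why: Bouveault formylation of the Grignard reagent should add the C8 carbon as the aldehyde without touching the C10 stereocentre.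

Step 6
Reactants: 9 (R)-4-(tert-butyldimethylsilyloxy)-3-methylbutanal; 10 methyl propiolate
Product: 12 methyl (4S,6R)-7-(tert-butyldimethylsilyloxy)-4-hydroxy-6-methylhept-2-ynoate, via zinc alkynylide 11 (not isolated)
Conditions: Me2Zn, ProPhenol ligand (cat., enantiomer for Re-face attack), Ph3P=O (cat.), toluene, 4 °C
Reagents that add atoms: none
Why: Catalytic asymmetric alkynylation by the dinuclear zinc–ProPhenol complex should deliver the alkynylide to the Re face of the aldehyde and so set C8 as S under catalyst control.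

Step 7
Reactants: 12 methyl (4S,6R)-7-(tert-butyldimethylsilyloxy)-4-hydroxy-6-methylhept-2-ynoate; 13 angelic acid
Product: 15 methyl (4S,6R)-4-(angeloyloxy)-7-(tert-butyldimethylsilyloxy)-6-methylhept-2-ynoate, via mixed anhydride 14 (not isolated)
Conditions: 13, 2,4,6-trichlorobenzoyl chloride, Et3N, toluene, rt; then 12, toluene, rt to 70 °C
Reagents that add atoms: none
Why: Yamaguchi esterification through the mixed anhydride should acylate the propargylic alcohol with retention at C8 and, run without DMAP, should avoid isomerisation of the Z-angelate to the tiglate.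

Step 8
Reactants: 15 methyl (4S,6R)-4-(angeloyloxy)-7-(tert-butyldimethylsilyloxy)-6-methylhept-2-ynoate
Product: 17 methyl (2Z,4S,6R)-4-(angeloyloxy)-7-(tert-butyldimethylsilyloxy)-2-(hydroxymethyl)-3-iodo-6-methylhept-2-enoate, via magnesium iodoallenolate 16 (not isolated)
Conditions: MgI2, monomeric CH2O (from cracked paraformaldehyde), CH2Cl2, 0 °C to rt, dark
Reagents that add atoms: magnesium iodide [Mg+2].[I-].[I-]; formaldehyde C=O
Why: In this halo-aldol reaction iodide should add to the ynoate β-carbon (C7), the iodoallenolate should be trapped at C11 by formaldehyde, and iodine should end syn to the ester carbonyl (2Z), the geometry usual for such adducts and the one needed for the later lactonisation.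

Step 9
Reactants: 17 methyl (2Z,4S,6R)-4-(angeloyloxy)-7-(tert-butyldimethylsilyloxy)-2-(hydroxymethyl)-3-iodo-6-methylhept-2-enoate
Product: 18 methyl (2Z,4S,6R)-2-(acetoxymethyl)-4-(angeloyloxy)-7-(tert-butyldimethylsilyloxy)-3-iodo-6-methylhept-2-enoate
Conditions: Ac2O, pyridine, CH2Cl2, 0 °C
Reagents that add atoms: acetic anhydride CC(=O)OC(C)=O
Why: Acetylation of the only free hydroxyl installs the C13 acetate of the target before ring B is formed.

Step 10
Reactants: 18 methyl (2Z,4S,6R)-2-(acetoxymethyl)-4-(angeloyloxy)-7-(tert-butyldimethylsilyloxy)-3-iodo-6-methylhept-2-enoate; 5 (E)-5-iodo-3-methylpent-2-enal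
Product: 21 (5R)-3-(acetoxymethyl)-5-[(E)-4-iodo-2-methylbut-1-enyl]-4-[(1S,3R)-1-(angeloyloxy)-4-(tert-butyldimethylsilyloxy)-3-methylbutyl]furan-2(5H)-one, via alkenylchromium 19 (not isolated), via hydroxy ester 20 (not isolated)
Conditions: CrCl2, NiCl2 (cat.), chiral sulfonamide–oxazoline ligand (enantiomer for Si-face attack), Et3N, THF, rt; then PPTS (cat.), CH2Cl2, rt
Reagents that add atoms: none
Why: In this Nozaki–Hiyama–Kishi coupling nickel should activate only the alkenyl iodide (the primary alkyl iodide of 5 is inert without cobalt), the alkenylchromium should add 1,2 to the enal with ligand-controlled Si-face attack that sets C6, and the 2Z geometry places the new alkoxide syn to the methyl ester so that lactonisation closes butenolide ring B.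

Step 11
Reactants: 21 the silyl ether from step 10
Product: 22 (5R)-3-(acetoxymethyl)-4-[(1S,3R)-1-(angeloyloxy)-4-hydroxy-3-methylbutyl]-5-[(E)-4-iodo-2-methylbut-1-enyl]furan-2(5H)-one
Conditions: HF·pyridine, pyridine, THF, 0 °C
Reagents that add atoms: none
Why: Buffered fluoride desilylation should free the primary C1 alcohol without touching the acetate, the angelate, the lactone or the alkyl iodide.

Step 12
Reactants: 22 the primary alcohol from step 11
Product: 23 (5R)-3-(acetoxymethyl)-4-[(1S,3R)-1-(angeloyloxy)-3-methyl-4-oxobutyl]-5-[(E)-4-iodo-2-methylbut-1-enyl]furan-2(5H)-one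
Conditions: Dess–Martin periodinane, NaHCO3, CH2Cl2, 0 °C
Reagents that add atoms: none
Why: Buffered Dess–Martin oxidation should give the α-branched C1 aldehyde under neutral conditions that epimerise neither C10 nor C6.

Step 13
Reactants: 23 the seco iodo-aldehyde from step 12
Product: 25 (4E,6R,8S,10R)-13-acetoxy-8-angeloyloxy-1-hydroxygermacra-4,7(11)-dien-12,6-olide (both C1 epimers), via alkylchromium 24 (not isolated)
Conditions: CrCl2 (excess), cobalt phthalocyanine Co(C32H16N8) (cat.), DMF, rt, syringe-pump addition to high dilution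
Reagents that add atoms: none
Why: Cobalt phthalocyanine, reduced by CrCl2, should turn the primary C2 iodide into the C2 radical, which CrCl2 captures as alkylchromium 24 (trivalent chromium), and 24 should add intramolecularly to the C1 aldehyde to give the carbocycle as its chromium alkoxide. The closest known reaction is the cobalt-catalysed alkyl variant of the Nozaki–Hiyama–Kishi reaction of primary alkyl iodides with aldehydes, used here as a macrocyclisation. The ten-membered ring is closed by carbonyl addition in the exo mode at C1=O, with ring B and the E-configured C4=C5 alkene as turn elements that bring C2 close to C1. The only new stereocentre is the C1 carbinol, left as a mixture because step 14 oxidises it, while C6, C8 and C10 are untouched under the neutral conditions. The step needs selectivity for the aldehyde over the lactone and the three esters and must not deprotonate the acidic C6–H, which the non-basic, aldehyde-selective alkylchromium secures; cyclisation over oligomerisation is favoured by slow addition and by the persistence of the alkylchromium, and the E alkene in the tether rules out radical cyclisation onto ring B through a six-membered ring.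

Step 14
Reactants: 25 the macrocyclic alcohol from step 13
Product: 26 (4E,6R,8S,10R)-13-acetoxy-8-angeloyloxy-1-oxogermacra-4,7(11)-dien-12,6-olide
Conditions: Dess–Martin periodinane, NaHCO3, CH2Cl2, 0 °C
Reagents that add atoms: none
Why: Buffered Dess–Martin oxidation should merge both C1 carbinol epimers into the C1 ketone without epimerising C10 or triggering an acid-induced transannular reaction.

Step 15
Reactants: 26 the macrocyclic ketone from step 14
Product: 27 (4R,5R,6S,8S,10R)-13-acetoxy-8-angeloyloxy-4,5-epoxy-1-oxogermacr-7(11)-en-12,6-olide (target)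
Conditions: dimethyldioxirane, acetone, −20 to 0 °C
Reagents that add atoms: dimethyldioxirane CC1(C)OO1
Why: Neutral dimethyldioxirane should epoxidise only the electron-rich trisubstituted C4=C5 alkene from the outer face of the ring, which in the allylic-strain-minimised conformer (C6–H eclipsing the alkene, C7 inside the ring) is the face of the C6–O bond, so the trans 4R,5R epoxide syn to the C6 oxygen should result.

**Compound list**

1 | but-3-yn-1-ol | C#CCCO | starting material
2 | dimethyl[(E)-4-(dimethylaluminiooxy)-2-methylbut-1-enyl]alane (alkenylalane) | C[Al](C)/C=C(\C)CCO[Al](C)C | intermediate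
3 | (E)-3-methylpent-2-ene-1,5-diol | OC/C=C(\C)CCO | intermediate
4 | (E)-5-hydroxy-3-methylpent-2-enal | O=C/C=C(\C)CCO | intermediate
5 | (E)-5-iodo-3-methylpent-2-enal | O=C/C=C(\C)CCI | intermediate
6 | (S)-3-bromo-2-methylpropan-1-ol | BrC[C@@H](C)CO | starting material
7 | (S)-(3-bromo-2-methylpropoxy)(tert-butyl)dimethylsilane | BrC[C@@H](C)CO[Si](C)(C)C(C)(C)C | intermediate
8 | (S)-[3-(tert-butyldimethylsilyloxy)-2-methylpropyl]magnesium bromide (Grignard reagent) | Br[Mg]C[C@@H](C)CO[Si](C)(C)C(C)(C)C | intermediate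
9 | (R)-4-(tert-butyldimethylsilyloxy)-3-methylbutanal | O=CC[C@@H](C)CO[Si](C)(C)C(C)(C)C | intermediate
10 | methyl propiolate | C#CC(=O)OC | starting material
11 | methyl 3-(methylzincio)propiolate (zinc alkynylide) | C[Zn]C#CC(=O)OC | intermediate
12 | methyl (4S,6R)-7-(tert-butyldimethylsilyloxy)-4-hydroxy-6-methylhept-2-ynoate | O[C@H](C#CC(=O)OC)C[C@@H](C)CO[Si](C)(C)C(C)(C)C | intermediate
13 | angelic acid, (Z)-2-methylbut-2-enoic acid | C/C=C(/C)C(=O)O | starting material
14 | angelic 2,4,6-trichlorobenzoic anhydride (mixed anhydride) | C/C=C(/C)C(=O)OC(=O)c1c(Cl)cc(Cl)cc1Cl | intermediate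
15 | methyl (4S,6R)-4-(angeloyloxy)-7-(tert-butyldimethylsilyloxy)-6-methylhept-2-ynoate | C/C=C(/C)C(=O)O[C@H](C#CC(=O)OC)C[C@@H](C)CO[Si](C)(C)C(C)(C)C | intermediate
16 | magnesium iodoallenolate of 15 | COC(O[Mg]I)=C=C(I)[C@@H](OC(=O)/C(C)=C\C)C[C@@H](C)CO[Si](C)(C)C(C)(C)C | intermediate
17 | methyl (2Z,4S,6R)-4-(angeloyloxy)-7-(tert-butyldimethylsilyloxy)-2-(hydroxymethyl)-3-iodo-6-methylhept-2-enoate | C/C=C(/C)C(=O)O[C@H](/C(I)=C(\CO)C(=O)OC)C[C@@H](C)CO[Si](C)(C)C(C)(C)C | intermediate
18 | methyl (2Z,4S,6R)-2-(acetoxymethyl)-4-(angeloyloxy)-7-(tert-butyldimethylsilyloxy)-3-iodo-6-methylhept-2-enoate | C/C=C(/C)C(=O)O[C@H](/C(I)=C(\COC(C)=O)C(=O)OC)C[C@@H](C)CO[Si](C)(C)C(C)(C)C | intermediate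
19 | alkenylchromium dichloride from 18 (chromium at C7) | C/C=C(/C)C(=O)O[C@H](/C([Cr](Cl)Cl)=C(\COC(C)=O)C(=O)OC)C[C@@H](C)CO[Si](C)(C)C(C)(C)C | intermediate
20 | open-chain hydroxy ester (6R,8S,10R; C6 carbinol syn to the methyl ester across C7=C11) | C/C=C(/C)C(=O)O[C@@H](C[C@@H](C)CO[Si](C)(C)C(C)(C)C)/C(=C(\COC(C)=O)C(=O)OC)[C@H](O)/C=C(\C)CCI | intermediate
21 | (5R)-3-(acetoxymethyl)-5-[(E)-4-iodo-2-methylbut-1-enyl]-4-[(1S,3R)-1-(angeloyloxy)-4-(tert-butyldimethylsilyloxy)-3-methylbutyl]furan-2(5H)-one | C/C=C(/C)C(=O)O[C@@H](C[C@@H](C)CO[Si](C)(C)C(C)(C)C)C1=C(COC(C)=O)C(=O)O[C@@H]1/C=C(\C)CCI | intermediate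
22 | (5R)-3-(acetoxymethyl)-4-[(1S,3R)-1-(angeloyloxy)-4-hydroxy-3-methylbutyl]-5-[(E)-4-iodo-2-methylbut-1-enyl]furan-2(5H)-one | C/C=C(/C)C(=O)O[C@@H](C[C@@H](C)CO)C1=C(COC(C)=O)C(=O)O[C@@H]1/C=C(\C)CCI | intermediate
23 | (5R)-3-(acetoxymethyl)-4-[(1S,3R)-1-(angeloyloxy)-3-methyl-4-oxobutyl]-5-[(E)-4-iodo-2-methylbut-1-enyl]furan-2(5H)-one | C/C=C(/C)C(=O)O[C@@H](C[C@@H](C)C=O)C1=C(COC(C)=O)C(=O)O[C@@H]1/C=C(\C)CCI | intermediate
24 | alkylchromium dichloride from 23 (chromium at C2) | C/C=C(/C)C(=O)O[C@@H](C[C@@H](C)C=O)C1=C(COC(C)=O)C(=O)O[C@@H]1/C=C(\C)CC[Cr](Cl)Cl | intermediate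
25 | (4E,6R,8S,10R)-13-acetoxy-8-angeloyloxy-1-hydroxygermacra-4,7(11)-dien-12,6-olide, C1 epimers | C/C=C(/C)C(=O)O[C@H]1C[C@@H](C)C(O)CC/C(C)=C/[C@H]2OC(=O)C(COC(C)=O)=C12 | intermediate
26 | (4E,6R,8S,10R)-13-acetoxy-8-angeloyloxy-1-oxogermacra-4,7(11)-dien-12,6-olide | C/C=C(/C)C(=O)O[C@H]1C[C@@H](C)C(=O)CC/C(C)=C/[C@H]2OC(=O)C(COC(C)=O)=C12 | intermediate
27 | (4R,5R,6S,8S,10R)-13-acetoxy-8-angeloyloxy-4,5-epoxy-1-oxogermacr-7(11)-en-12,6-olide | C/C=C(/C)C(=O)O[C@H]1C[C@@H](C)C(=O)CC[C@@]2(C)O[C@@H]2[C@H]2OC(=O)C(COC(C)=O)=C12 | target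

**Totals.** Total step count: 15. Longest linear sequence: 12 steps (steps 4 to 15, from 6).

**Steps most likely to fail**

Step 13: the ring closure of alkylchromium 24 may be slower than oligomerisation or than loss of the C2–chromium bond by protonation. The fallback sets out from alcohol 22 and forms the same bond by acyl cross-coupling instead of carbonyl addition. Oxidation with TEMPO and PhI(OAc)2 in aqueous MeCN would give the carboxylic acid F1. 2,2′-Dipyridyl disulfide and PPh3 would turn it into the S-(2-pyridyl) thioester F2. A nickel/zirconium-mediated intramolecular ketone synthesis (NiBr2·DME, 4,4′-di-tert-butyl-2,2′-bipyridine, Cp2ZrCl2, Zn, DMI, slow addition) would then join C1 to C2 and come back to the route at ketone 26.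

Step 8: the β-substituted ynoate may add iodide sluggishly, or formaldehyde may be captured with the wrong alkene geometry. The fallback sets out from 15 and brings C13 in by cross-coupling on the finished ring B. Addition of I2 (CuI cat., MeCN) would give the E-2,3-diiodo enoate F3, whose β-iodide is the one syn to the ester. Coupling of that iodide with 5 under the conditions of step 10 would give the α-iodobutenolide F4. Stille coupling with Bu3SnCH2OH (Pd(PPh3)4, toluene) would give the hydroxymethyl butenolide F5, and acetylation (Ac2O, pyridine) comes back to the route at 21.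

Step 10: the hindered tetrasubstituted alkenyl iodide may give poor facial selectivity at C6, and the alkenylchromium may lose the allylic angelate by β-elimination. The fallback sets out from 5 and 18 and sets C6 by reagent-controlled reduction. Pinnick oxidation of 5 (NaClO2, NaH2PO4, 2-methylbut-2-ene) would give (E)-5-iodo-3-methylpent-2-enoic acid F6, and EDC coupling with MeNHOMe·HCl would give the Weinreb amide F7. Iodine–magnesium exchange on 18 (i-PrMgCl·LiCl, −78 °C) and acylation by F7 would give the dienone F8. Corey–Bakshi–Shibata reduction of its C6 ketone (Me-CBS oxazaborolidine, catecholborane) would give hydroxy ester 20, which lactonises and comes back to the route at 21.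

**Further compounds**

F1 | step 13 | (2R,4S)-4-(angeloyloxy)-4-[(5R)-4-(acetoxymethyl)-2-[(E)-4-iodo-2-methylbut-1-enyl]-5-oxo-2,5-dihydrofuran-3-yl]-2-methylbutanoic acid | C/C=C(/C)C(=O)O[C@@H](C[C@@H](C)C(=O)O)C1=C(COC(C)=O)C(=O)O[C@@H]1/C=C(\C)CCI
F2 | step 13 | S-(pyridin-2-yl) thioester of F1 | C/C=C(/C)C(=O)O[C@@H](C[C@@H](C)C(=O)Sc1ccccn1)C1=C(COC(C)=O)C(=O)O[C@@H]1/C=C(\C)CCI
F3 | step 8 | methyl (2E,4S,6R)-4-(angeloyloxy)-7-(tert-butyldimethylsilyloxy)-2,3-diiodo-6-methylhept-2-enoate | C/C=C(/C)C(=O)O[C@H](/C(I)=C(\I)C(=O)OC)C[C@@H](C)CO[Si](C)(C)C(C)(C)C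
F4 | step 8 | (5R)-3-iodo-5-[(E)-4-iodo-2-methylbut-1-enyl]-4-[(1S,3R)-1-(angeloyloxy)-4-(tert-butyldimethylsilyloxy)-3-methylbutyl]furan-2(5H)-one | C/C=C(/C)C(=O)O[C@@H](C[C@@H](C)CO[Si](C)(C)C(C)(C)C)C1=C(I)C(=O)O[C@@H]1/C=C(\C)CCI
F5 | step 8 | (5R)-3-(hydroxymethyl)-5-[(E)-4-iodo-2-methylbut-1-enyl]-4-[(1S,3R)-1-(angeloyloxy)-4-(tert-butyldimethylsilyloxy)-3-methylbutyl]furan-2(5H)-one | C/C=C(/C)C(=O)O[C@@H](C[C@@H](C)CO[Si](C)(C)C(C)(C)C)C1=C(CO)C(=O)O[C@@H]1/C=C(\C)CCI
F6 | step 10 | (E)-5-iodo-3-methylpent-2-enoic acid | OC(=O)/C=C(\C)CCI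
F7 | step 10 | (E)-5-iodo-N-methoxy-N,3-dimethylpent-2-enamide | CON(C)C(=O)/C=C(\C)CCI
F8 | step 10 | dienone (C6 ketone) corresponding to hydroxy ester 20 | C/C=C(/C)C(=O)O[C@@H](C[C@@H](C)CO[Si](C)(C)C(C)(C)C)/C(=C(\COC(C)=O)C(=O)OC)C(=O)/C=C(\C)CCI
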